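## Retrosynthetic overview
- The C-ring chromone comes from oxidative cyclization of a 2'-hydroxychalcone (I2/DMSO), so the target disconnects to the chalcone **6**.
- The chalcone comes from a Claisen–Schmidt condensation of phloroacetophenone (**5**) with the chromene aldehyde **4**.
- The 2,2-dimethylpyran ring of **4** is made by a propargyl Claisen rearrangement, [1,5]-H shift and 6π-oxa-electrocyclization of the 4-O-(1,1-dimethylpropargyl) ether **3** of protocatechualdehyde. The only free ortho carbon is C5, which fixes the regiochemistry.
- Ring-forming order: the B-ring-fused pyran first, then the chalcone, then the C-ring chromone.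

**Assumption:** the given SMILES has no stereocentres, so the target is achiral. There is no enantiomer to control, and no step creates or destroys a stereocentre. The only stereo-element is the E-alkene of chalcone **6**, which is lost on cyclization.

## Route

**Step 1**
Reactants: **1** 3,4-dihydroxybenzaldehyde; **2** 3-chloro-3-methylbut-1-yne
Product: **3** 3-hydroxy-4-[(2-methylbut-3-yn-2-yl)oxy]benzaldehyde
Conditions: K2CO3 (1.0 equiv), KI (cat.), DMF, 60 °C
Reagents that add atoms: 3-chloro-3-methylbut-1-yne, C#CC(C)(C)Cl
Why: Williamson-type O-alkylation. The 4-OH is para to CHO and much more acidic than the 3-OH, so one equivalent of base gives the 4-O-propargyl ether selectively.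

**Step 2**
Reactants: **3**
Product: **4** 8-hydroxy-2,2-dimethyl-2H-chromene-6-carbaldehyde
Conditions: PhNEt2, 200 °C, N2, 3 h (sealed tube or microwave)
Reagents that add atoms: none
Why: Aromatic propargyl Claisen [3,3] rearrangement gives an allenyl dienone. Tautomerization, a 1,5-H shift and 6π-oxa-electrocyclization then close the 2,2-dimethyl-2H-chromene. The rearrangement can only reach C5, because C3 carries the OH. No stereocentre is formed.

**Step 3**
Reactants: **4** chromene aldehyde; **5** 2',4',6'-trihydroxyacetophenone
Product: **6** (E)-3-(8-hydroxy-2,2-dimethyl-2H-chromen-6-yl)-1-(2,4,6-trihydroxyphenyl)prop-2-en-1-one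
Conditions: 50% aq. KOH (about 6 equiv), EtOH, rt, 48 h; then acidify with 1 M HCl to pH about 4
Reagents that add atoms: none
Why: Claisen–Schmidt (aldol/E1cB) condensation of the acetophenone enolate with the non-enolizable aldehyde. The B-ring phenoxide is meta to CHO, so it only mildly deactivates the aldehyde. Excess base covers all the phenols. Any flavanone formed by oxa-Michael closure is also carried forward in Step 4.

**Step 4**
Reactants: **6**
Product: **7** Yinyanghuo E, 5,7-dihydroxy-2-(8-hydroxy-2,2-dimethyl-2H-chromen-6-yl)-4H-chromen-4-one
Conditions: I2 (0.2 equiv), DMSO, 120 °C, 2 h; quench with aq. Na2S2O3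
Reagents that add atoms: none (I2 is catalytic and DMSO is the terminal oxidant)
Why: Oxidative cyclization of a 2'-hydroxychalcone. Oxa-Michael closure gives the flavanone, and iodination/elimination (HI loss) gives the flavone. The chalcone or flavanone converges on the flavone, which is achiral.

## Final checks
- **Target match:** the B-ring has C1' on the chromone, C3' carbon on the vinyl CH=, C4'–O in the pyran and C5'–OH. This is exactly the 8-OH chromene-6-yl unit in **4** (C6 attached, C8a–O ring oxygen, C8–OH). The A-ring 5,7-diOH comes from **5**. The formula is C20H16O6, with 16 H confirmed from the SMILES.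
- **Atom accounting:**
  - **1** (C7H6O3) + **2** (C5H7Cl) − HCl gives **3** (C12H12O3).
  - **3** isomerizes to **4** (C12H12O3).
  - **4** + **5** (C8H8O4) − H2O gives **6** (C20H18O6).
  - **6** − 2H gives **7** (C20H16O6).
- **Functional-group survival:** the free phenols and the chromene alkene tolerate KOH. The aldehyde is consumed in Step 3. Catalytic I2 is the only possible concern for the chromene in Step 4.
- **Stereochemistry:** no stereocentres exist, so none can be scrambled.

## Compound list
1 | 3,4-dihydroxybenzaldehyde | O=Cc1ccc(O)c(O)c1 | starting material
2 | 3-chloro-3-methylbut-1-yne | C#CC(C)(C)Cl | starting material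
3 | 3-hydroxy-4-[(2-methylbut-3-yn-2-yl)oxy]benzaldehyde | O=Cc1ccc(OC(C)(C)C#C)c(O)c1 | intermediate
4 | 8-hydroxy-2,2-dimethyl-2H-chromene-6-carbaldehyde | O=Cc1cc(O)c2OC(C)(C)C=Cc2c1 | intermediate
5 | 2',4',6'-trihydroxyacetophenone (phloroacetophenone) | CC(=O)c1c(O)cc(O)cc1O | starting material
6 | (E)-3-(8-hydroxy-2,2-dimethyl-2H-chromen-6-yl)-1-(2,4,6-trihydroxyphenyl)prop-2-en-1-one | O=C(/C=C/c1cc(O)c2OC(C)(C)C=Cc2c1)c1c(O)cc(O)cc1O | intermediate
7 | Yinyanghuo E | CC1(C)C=Cc2cc(-c3cc(=O)c4c(O)cc(O)cc4o3)cc(O)c2O1 | target (achiral)

**Total steps:** 4. **Longest linear sequence:** 4 steps, from **1**.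

## Steps most likely to fail
1. **Step 3 (Claisen–Schmidt on the tri-phenoxide acetophenone):** the enolate forms poorly, so conversion may be low.
   Fallback: use 2'-hydroxy-4',6'-bis(MOM-oxy)acetophenone, made from **5** with MOMCl/K2CO3, for the condensation and cyclization. Remove the MOM groups at the end with HCl/MeOH, a protecting-group strategy that adds two steps.
2. **Step 4 (I2/DMSO in the presence of the chromene alkene):** iodination or decomposition of the C3=C4 double bond is possible.
   Fallback: carry propargyl ether **3** through the Claisen–Schmidton/flavone sequence first. Then form the pyran last on the flavone with a gold(I)-catalysed or thermal propargyl Claisen cyclization, which changes the ring-formation order.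
3. **Step 1 (regioselective mono-O-propargylation of the catechol):** bis-ether or C-alkylation by-products could form.
   Fallback: start from commercial 3-benzyloxy-4-hydroxybenzaldehyde, propargylate, run the Claisen cyclization, then remove the benzyl group with BCl3/pentamethylbenzene at −78 °C instead of hydrogenolysis, which would reduce the chromene.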